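All runs are simulated from invented constants; scatter was added.

Late in a run, the target in a flask can be set against the substrate that has gone. That comparison carries the reckoning below for the south-east flask, whose course is wanted up to 6.0 h.

| setting | south-east | north-west | flask |
|---|---|---|---|
| substrate | 0.20 M (fed, over 50 min) | 0.20 M (fed, over 50 min) | 0.20 M (fed, over 50 min) |
| partner | 0.20 M | 0.40 M | 0.200 M |
| remark | the very flask that is asked about, followed so far | run made earlier |  |
| time |  |  | 6.0 h |

- south-east (time / h: target / %, substrate / %): 0.133: 2.3, 13.6; 0.333: 5.7, 30.9; 0.667: 19.5, 51.1; 1.00: 31.1, 51.0; 1.33: 37.3, 40.2; 2.00: 46.4, 27.5; 2.50: 48.3, 18.9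
- north-west (time / h: target / %, substrate / %): 0.500: 19.9, 28.7; 0.667: 28.3, 33.4; 1.00: 46.8, 24.4; 1.50: 56.1, 11.5; 2.50: 60.9, 1.4; 4.00: 60.1, 1.3; 6.00: 58.1, 0

(each reading ± 1 percentage point)

- percentages count the whole charge, also what has not yet gone in

- amount of target in percent of the substrate charged, at 40 min, 2.0 h, 4.0 h and 6.0 h

The first estimate is a share. Pooling the south-east readings at 2.00 h and 2.50 h gives target over substrate gone as 61.7%. This share of consumed substrate found as target, the selectivity, is carried through the reckoning. The north-west flask, with twice the partner, tests it on other readings: at 4.00 h the share predicts 60.9%, and the reading is 60.1%.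

The second estimate is a clock. Taking substrate and partner to fall one to one, c(substrate) equals c(partner) in the south-east flask after the feed, so the reciprocal of c(substrate) should rise in a straight line with slope k. The readings from 1.00 h to 2.50 h give 11.1 /M/h. Running that line on and multiplying the substrate gone by the share puts target at 56.9% at 6.0 h.

The weak link is k, which rests on two readings. On the same one-to-one count, partner in the north-west flask is taken to exceed substrate by 0.200 M after the feed, and the logarithm of c(partner)/c(substrate) from 1.00 h to 1.50 h then gives 6.43 /M/h. The mean of the two is 8.76 /M/h, which gives 45.1% at 2.0 h, 53.1% at 4.0 h and 55.9% at 6.0 h. At 40 min the feed is still running: the share gives 17.8%, the reading is 19.5%, and their mean is 18.6%.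

The forecast reads 18.5%, 45%, 51% and 52.5%, on the ground that “selectivity is about 60% and does not depend on partner”. At 6.0 h it stands lower than this reckoning.

The flask gives 18.5%, 46.1%, 53.9% and 56.5%.

    substrate + partner → target (k = 5.70 /M/h)
    substrate + partner → isomer of the product (k = 1.45 /M/h)
    substrate + partner → second isomer (k = 1.80 /M/h)
    partner + target → over-reaction product (k = 0.105 /M/h)

In the flask asked about, the half-life of target by the loss to over-reaction product alone, 33 h with the other concentrations as charged, is longer than the 6.0 h asked, and over-reaction product stands at 1.11% at that time. With 9.6% of the substrate left, the share 61.7% gives 55.8% of target, and the flask holds 56.5%.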